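**Plan**

- Retrosynthesis: the C4 hydroxyl is masked as a 2-naphthylmethyl ether. Ring A is then cut at O1–C2 and C3–C4 (retro-[4+2]) into a 2-(arylmethoxymethylidene)cyclohexane-1,3-dione and nonadec-1-ene. The heterodiene is cut at its enol-ether C–O bond and its exocyclic C=C into cyclohexane-1,3-dione, an orthoformate carbon and the alcohol.
- Enabling feature: ring A (O1, C2, C3, C4, C4a, C8a) is a dihydropyran whose enol ether O1–C8a=C4a is conjugated with the C5 ketone of ring B. It is therefore the formal adduct of the O=C–C=C unit of a 2-alkylidene-1,3-dione with a terminal alkene.
- Forward: ring B is bought. The one-carbon unit (future C4) is attached at the dione C2, its oxygen substituent is exchanged, ring A is closed by intermolecular oxa-Diels–Alder reaction with the C19 alkene, and the ether is removed.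
- Stereochemistry: C2 and C4 both arise in the cycloaddition. The absolute sense comes from a chiral copper–bis(oxazoline) Lewis acid, and the cis relationship from an endo-alkyl, outside-alkoxy transition state. No later step touches either centre.

Key step: step 3

Assumption: atom labels follow the chromene numbering of the target. The sense of induction of the copper catalyst on this substrate class is not established, so the enantiomer of the ligand, 2,2'-(propane-2,2-diyl)bis(4-tert-butyl-4,5-dihydrooxazole), is to be chosen after the first run to deliver the (2S,4R) series.

**Route**

Step 1
Reactants: 1 cyclohexane-1,3-dione; 2 triethyl orthoformate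
Product: 3 2-(ethoxymethylidene)cyclohexane-1,3-dione
Conditions: HC(OEt)3 (1.5 equiv), Ac2O (2.5 equiv), 120 °C, volatiles distilled off
Reagents that add atoms: none
Why: Claisen-type alkoxymethylenation, in which acetic anhydride turns the orthoformate into a diethoxycarbenium equivalent that is attacked by C2 of the enolised dione, and loss of ethanol gives the push–pull enol ether, which has no geometric isomers because the dione is symmetrical.

Step 2
Reactants: 3 2-(ethoxymethylidene)cyclohexane-1,3-dione; 4 naphthalen-2-ylmethanol
Product: 5 2-[(naphthalen-2-ylmethoxy)methylidene]cyclohexane-1,3-dione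
Conditions: 4 (1.2 equiv), PPTS (2 mol %), toluene, 70 °C, reduced pressure (EtOH removed)
Reagents that add atoms: none
Why: Vinylogous transesterification by addition–elimination at the doubly activated enol-ether carbon, driven by removal of ethanol; the 2-naphthylmethyl group is chosen because it should ionise less readily from this vinylogous ester oxygen under Lewis acid than more electron-rich benzyl groups, yet is still cleaved oxidatively.

Step 3
Reactants: 5 2-[(naphthalen-2-ylmethoxy)methylidene]cyclohexane-1,3-dione; 6 nonadec-1-ene
Product: 7 (2S,4R)-2-heptadecyl-4-(naphthalen-2-ylmethoxy)-2,3,4,6,7,8-hexahydro-5H-chromen-5-one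
Conditions: [Cu(t-Bu-box)](SbF6)2 (10 mol %, enantiomer giving the (2S,4R) adduct), 6 (4 equiv), 4 Å MS, CH2Cl2, 10 kbar, 25 °C
Reagents that add atoms: none
Why: Proposed new method: the divalent copper cation should chelate 5 through one ring carbonyl and the naphthylmethoxy oxygen (the two ring carbonyls of a cyclic 1,3-dione diverge and cannot bind one metal together), which makes the alkoxymethylidene carbon C4 oxocarbenium-like and leaves the other O=C–C=C unit as the reacting 1-oxadiene; the CH2 terminus of 6 then bonds to C4 while the internal carbon, carrying the developing positive charge, is captured by the free carbonyl oxygen (O1–C2) in a concerted but asynchronous inverse-electron-demand [4+2] cycloaddition. The closest known reaction types are the divalent-copper bis(oxazoline)-catalysed oxa-Diels–Alder reactions of chelating α,β-unsaturated carbonyl heterodienes (alkoxy-substituted ones included) with enol ethers, the carbonyl-ene reactions of simple 1-alkenes promoted by the same cationic complexes, and pressure-accelerated oxa-Diels–Alder additions of alkylidene-1,3-dicarbonyl compounds; none joins an alkoxymethylidene dione to an unactivated alkene. Ring A is closed by intermolecular cycloaddition, four of its atoms coming from O=C–C=C of 5 and two from C=C of 6. C4 is set by the ligand, whose tert-butyl group should shield one face of the chelated alkoxymethylidene carbon, and C2 is set relative to C4 by the suprafacial endo-alkyl transition state, which places the heptadecyl group cis to the outside alkoxy group. The step needs regio-, endo- and facial selectivity: regiochemistry follows Markovnikov polarisation of the terminal alkene, the alkoxy group is held outside by the chelate itself, and the compact endo arrangement is the one favoured by pressure, which also supplies the rate that the donor-substituted heterodiene and the unactivated alkene lack.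

Step 4
Reactants: 7 (2S,4R)-2-heptadecyl-4-(naphthalen-2-ylmethoxy)-2,3,4,6,7,8-hexahydro-5H-chromen-5-one
Product: 8 (2S,4R)-2-heptadecyl-4-hydroxy-2,3,4,6,7,8-hexahydro-5H-chromen-5-one
Conditions: DDQ (1.3 equiv), CH2Cl2/pH 7 phosphate buffer (10:1), 0 °C to 20 °C
Reagents that add atoms: none
Why: Oxidative 2-naphthylmethyl ether cleavage, in which DDQ abstracts the arylmethyl hydride, water adds to the resulting oxocarbenium ion and the hemiacetal collapses, so the C4–O bond is never broken and both stereocentres are retained, while the buffer keeps the allylic C4 position from acid-promoted ionisation.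

**Compound list**

1 | cyclohexane-1,3-dione | O=C1CCCC(=O)C1 | starting material
2 | triethyl orthoformate | CCOC(OCC)OCC | starting material
3 | 2-(ethoxymethylidene)cyclohexane-1,3-dione | CCOC=C1C(=O)CCCC1=O | intermediate
4 | naphthalen-2-ylmethanol | OCc1ccc2ccccc2c1 | starting material
5 | 2-[(naphthalen-2-ylmethoxy)methylidene]cyclohexane-1,3-dione | O=C1CCCC(=O)C1=COCc1ccc2ccccc2c1 | intermediate
6 | nonadec-1-ene | CCCCCCCCCCCCCCCCCC=C | starting material
7 | (2S,4R)-2-heptadecyl-4-(naphthalen-2-ylmethoxy)-2,3,4,6,7,8-hexahydro-5H-chromen-5-one | CCCCCCCCCCCCCCCCC[C@H]1C[C@@H](OCc2ccc3ccccc3c2)C2=C(CCCC2=O)O1 | intermediate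
8 | (2S,4R)-2-heptadecyl-4-hydroxy-2,3,4,6,7,8-hexahydro-5H-chromen-5-one | CCCCCCCCCCCCCCCCC[C@H]1C[C@@H](O)C2=C(CCCC2=O)O1 | target

**Step count**

Total steps: 4. Longest linear sequence: 4 (1 → 3 → 5 → 7 → 8).

**Steps most likely to fail**

Step 3 (proposed new method). Several processes may defeat it:
- the unactivated alkene may not engage the donor-substituted heterodiene at a useful rate, or the product may hold the catalyst and stop turnover;
- proton loss from the developing cation may divert the reaction to an ene-type adduct;
- the Lewis acid may ionise the naphthylmethyl–oxygen bond or the C4–O bond of the product;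
- endo or facial discrimination may be incomplete.

The fallback uses known chemistry only, sets out from 1 and comes back to the route at 8. Ring A is closed by C–O bond formation instead of cycloaddition. Compound 1 is C-acetylated (Ac2O, Et3N, then catalytic DMAP for the O-to-C acyl shift) to 2-acetylcyclohexane-1,3-dione F1, which can also be bought. Its ring enol is O-methylated (HC(OMe)3, catalytic TsOH, MeOH) to 2-acetyl-3-methoxycyclohex-2-en-1-one F2. The diisopinocampheylboron enolate of the acetyl group (Ipc2BCl, Et3N, Et2O, −78 °C, reagent antipode chosen for the S carbinol) adds to octadecanal in a boron aldol reaction to give 2-[(3S)-3-hydroxyicosanoyl]-3-methoxycyclohex-2-en-1-one F3. Hydroxyl-directed Evans–Saksena reduction (Me4NBH(OAc)3, MeCN/AcOH, −30 °C) should give the 1,3-anti diol 2-[(1R,3S)-1,3-dihydroxyicosyl]-3-methoxycyclohex-2-en-1-one F4. Intramolecular addition–elimination of the distal hydroxyl at the methoxy-bearing enone carbon (catalytic DBU, THF) then expels methanol and closes ring A to 8. The anti-diol is the relationship that corresponds to the cis-2,4 ring.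

Step 2. The alkoxy exchange may stall at equilibrium, and adventitious water may hydrolyse the vinylogous ester to the hydroxymethylidene dione. The fallback sets out from 2 and comes back at 5. It moves the exchange to the orthoester stage, where it is classical. Compound 2 is heated with three equivalents of 4 and catalytic TsOH while ethanol distils, to give tris(naphthalen-2-ylmethyl) orthoformate F5. F5 is then condensed with 1 in Ac2O in the manner of step 1, which gives 5 directly and bypasses 3.

Step 4. The quinone may over-oxidise the allylic alcohol, or the acidic hydroquinone may promote ionisation at C4 with loss of water or epimerisation. The fallback sets out from 7 and comes back at 8. It changes the cleavage from oxidative to reductive: hydrogenolysis (H2, 1 atm, Pd/C, EtOAc, 20 °C). Naphthylmethyl ethers undergo this readily under neutral conditions, and the tetrasubstituted enol-ether double bond should not be reduced. New compounds on the way: none F0.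

**Further compounds**

F1 | step 3 | 2-acetylcyclohexane-1,3-dione | CC(=O)C1C(=O)CCCC1=O
F2 | step 3 | 2-acetyl-3-methoxycyclohex-2-en-1-one | COC1=C(C(C)=O)C(=O)CCC1
F3 | step 3 | 2-[(3S)-3-hydroxyicosanoyl]-3-methoxycyclohex-2-en-1-one | CCCCCCCCCCCCCCCCC[C@H](O)CC(=O)C1=C(OC)CCCC1=O
F4 | step 3 | 2-[(1R,3S)-1,3-dihydroxyicosyl]-3-methoxycyclohex-2-en-1-one | CCCCCCCCCCCCCCCCC[C@H](O)C[C@@H](O)C1=C(OC)CCCC1=O
F5 | step 2 | tris(naphthalen-2-ylmethyl) orthoformate | C(OCc1ccc2ccccc2c1)(OCc1ccc2ccccc2c1)OCc1ccc2ccccc2c1
F0 | step 4 | none | none
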